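## Analysis of the target

The target is a bicyclic labdane: a trans-fused decalin (ring A = C1–C5, C10; ring B = C5–C10) with a 3-methylidenepent-4-enyl chain (C11–C16) on C9. Six contiguous stereocentres sit on the decalin: C3 (equatorial secondary acetate), C4 (quaternary, axial methyl and equatorial CH2OH), C5 (ring-fusion H), C8 (tertiary alcohol with methyl), C9, and C10 (quaternary methyl). Read from the SMILES they are 3R,4S,5S,8S,9R,10R. The 8-hydroxyl, H5, C11 and the hydroxymethyl group lie on one face; the C8, C10 and C4 methyls and the acetate lie on the other. C11 is therefore axial on C9, between two fully substituted carbons and anti to two axial methyls. This is the less stable C9 configuration, and neither equilibration nor a face-selective addition to a C9 carbonyl or alkene will produce it. The sensitive groups are the 2-substituted 1,3-diene (dissolving metal, acid, polymerisation), the tertiary alcohol (dehydration) and the monoacetate of a 1,3-diol (acyl shift to the primary hydroxyl under base). The difficulty is the C8–C9–C10 triad, then the C4 quaternary centre and the differentiation of the two diol hydroxyls. The strategy rests on ring B: C8 (O, CH3) and C5 are 1,4 to each other, with the C8 oxygen on the face of H5 and C11. C5–C6–C7–C8 plus that oxygen is thus a latent 2-methylfuran, and C9–C10 is a latent (Z)-trisubstituted enoate whose geometry encodes the C9/C10 relationship.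

## Retrosynthetic reasoning

**32 ⇐ 31 ⇐ 30.** The last operations are protecting-group moves on the 1,3-diol. The acetate must sit on the hindered secondary oxygen while the more reactive primary hydroxyl stays free. The primary oxygen is therefore silylated in 31, the acetate is put on 30, and the silyl ether comes off last under weakly acidic conditions so that the acetate does not migrate.

**30 ⇐ 27 + 28.** The chain is cut at C12–C13, its only sp3–sp2 bond. This leaves a vinyl group on C9 in 27, which tolerates dissolving metal, hydride and base, and the four-carbon chlorodiene 28, which is bought. Forward, the vinyl group is hydroborated to 29 and cross-coupled. The diene is thus absent during every reduction.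

**27 ⇐ 26 ⇐ 25.** Selective silylation of the primary hydroxyl and reduction of the C3 ketone. C3 is set by axial hydride attack on the ketone next to the quaternary C4.

**25 ⇐ 23.** The C4–CH2OH bond and the C5–H bond are cut together. Both arise from enone 23 in one reductive operation that forms the trans ring fusion and the C4 quaternary centre, each steered by the axial C10 methyl. No stereochemical information at C3, C4 or C5 has to be carried in.

**23 ⇐ 22 ⇐ 21 ⇐ 20.** The enone and the 8-hydroxyl of 23 are the two ends of a broken C5–O bond. Reconnecting them gives the oxygen-bridged ketone 22, which comes from silyl ether 20 by desilylation (21) and oxidation. The bridge protects the tertiary oxygen during the C11 chemistry and locks its configuration to C9.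

**20 ⇐ 19 ⇐ 18 ⇐ 17.** C11=C12 is cut by a one-carbon olefination of aldehyde 19, reached from ester 17 through alcohol 18. This must be done before C3 becomes a ketone: a carbonyl at C11 makes the C8–O bond β to it, and the bridge could then open on the wrong side.

**17 ⇐ 16.** Removal of two hydrogens returns the C6=C7 alkene of the cycloadduct. Forward, hydrogenation shuts off cycloreversion.

**16 ⇐ 15.** The key disconnection cuts C5–C10 and C8–C9, a retro-[4+2] to a 2,5-dialkylfuran (C5–C8 and oxygen) and a (Z)-enoate (C9=C10) joined by C1–C4. These two bonds close both rings and fix C8, C9 and C10 together; a concerted addition is the only process that turns alkene geometry directly into the axial C11. Forward, the reaction must overcome the aromaticity of the furan and the low reactivity of a β,β-disubstituted ester.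

**15 ⇐ 14 ⇐ 12 (via 13).** The C10–CH3 bond is cut by syn carbometalation of ynoate 14, and the C9–C11 bond by acylation of acetylide 13. Both are placed after the furan is built, so the ester never meets the organomagnesium step.

**12 ⇐ 11 ⇐ 10.** The furan is opened to its 1,4-dicarbonyl form: C5 as a ketone, C8 as a ketal. The alkyne carries silicon until the basic steps are over.

**10 ⇐ 7 + 9 (from 8).** The C5–C6 bond is cut by acyl substitution of amide 7 with organomagnesium 9.

**7 ⇐ 6 ⇐ 5 ⇐ 2 + 3 (via 4).** The C3–C4 bond is an auxiliary-controlled syn aldol. These two centres are erased later; their job is to carry absolute configuration into the cycloaddition.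

**2 ⇐ 1.** Oxidation of the commercial silylated pentynol.

## Alternatives that were turned down

**Alternative 1:** Ring B is cut at C7–C8 and treated as the ring-expanded form of a hydrindane in which C8 is the carbonyl carbon of an acetyl group on a hydroxylated C9. Forward, a Lewis acid that binds both oxygens (an aluminium alkoxide or BF3·OEt2) would drive the α-ketol shift of C7 from C9 to C8 and give A1, with the 4-methyl enone already in place.
- For: angular-methyl hydrindenones are made enantioselectively by catalysis, so C10 would not depend on an auxiliary relay. The 5→6 expansion is a known, thermodynamically driven reaction and does not revert. On precedent and reversibility it is stronger than the chosen key step.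
- Against: the shift must choose C7 over the fully substituted C10, which migrates more readily. The C8 configuration depends on a rotamer, not on a ring. Most seriously, A1 has a ketone at C9. C11 must be added to a carbonyl between two fully substituted carbons, and hydrogen must then reach C9 from the face of both axial methyls, against steric and hydroxyl-directed preferences alike.
- Comparison: the chosen route sets C8, C9 and C10 in one suprafacial event and never passes through a C9 carbonyl.

**Alternative 2:** The C9–C11 bond and a temporary C8–C12 bond are cut together, leading back to a trans-decalin 8-methyl-8-en-7-one with ring A complete (3-O and 4-CH2O as an acetonide). Forward, irradiation near 350 nm with allene A3 closes the cis-fused methylenecyclobutane A2, C11 bonding to the β-carbon C9 and the central allene carbon C12 to C8. Ozonolysis of the methylidene group and Baeyer–Villiger insertion between C8 and C12 would then turn the C8–C12 bond into C8–O with retention.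
- For: this is the only alternative that solves C9. The cyclobutane must be cis-fused, so the C8 oxygen and C11 end on one face, and addition anti to the axial C10 methyl makes it the right face. The reaction class is established, and C3, C4 and C5 are secure beforehand. On certainty of the key step and on ring A it is stronger than the chosen route.
- Against: the C7 ketone needed for excitation has no counterpart in the target and must be removed. C12 emerges at the acid oxidation level and must be brought down to CH2 before C13–C16 are added. The decalin enone needs a long linear preparation, and photochemistry limits throughput.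
- Comparison: the chosen route reaches the same syn 8-O/C11 relationship from an acyclic precursor, forms both rings in that step, and delivers C11 as an ester three routine steps from the vinyl group.

**Alternative 3:** Both rings are cut, at C5–C10 and C1–C2, to an acyclic trienone: an isopropenyl ketone (C9 carbonyl, C10=C1) linked through C8–C7–C6 to a 2-silyloxy diene (C5=C4–C3=C2). C8 comes from (S)-linalool A5 as a methoxymethyl ether. Forward, MgBr2·OEt2 chelates the ketone and ether oxygens, and the intramolecular Diels–Alder reaction gives the trans-decalin A4 with a C3–C4 silyl enol ether.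
- For: the diene is not aromatic, so the cycloaddition is irreversible and free of the thermodynamic risk of the chosen key step. On this point it is clearly stronger. C8 comes from the chiral pool, two rings form at once as in the chosen route, and the silyl enol ether allows C4 hydroxymethylation without a dissolving-metal step.
- Against: induction from C8 to C10 relies on a chelate, and the ring-fusion outcome relies on an endo/exo preference that the methyl on the dienophile weakens. Above all, A4 has the same C9 ketone as A1, so the axial C11 must again be installed against the facial bias of two axial methyls.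
- Comparison: the chosen route offers a C9 defined by alkene geometry, not by a late addition to a hindered ketone.

Key step: step 10

Assumption: the target is taken exactly as its SMILES defines it, 3R,4S,5S,8S,9R,10R, with C11 axial on C9 and anti to the C10 methyl. Labdane locants (C1–C20) are used for all ring compounds, including their names, where "decalin" and "octalin" stand for deca- and octahydronaphthalene with C5/C10 as the fusion atoms.
Assumption: 5-(trimethylsilyl)pent-4-yn-1-ol, 2-(2-bromoethyl)-2-methyl-1,3-dioxolane and chloroprene (as a stabilised solution) are bought.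

## Route

Step 1
Reactants: 1 5-(trimethylsilyl)pent-4-yn-1-ol
Product: 2 5-(trimethylsilyl)pent-4-ynal
Conditions: Dess–Martin periodinane, CH2Cl2, 0 °C to rt
Reagents that add atoms: none
Why: Dess–Martin oxidation of a primary alcohol stops at the aldehyde and leaves the silylalkyne untouched; 2 is used at once.

Step 2
Reactants: 2 5-(trimethylsilyl)pent-4-ynal; 3 (S)-4-benzyl-3-propionyloxazolidin-2-one
Product: 5 (S)-4-benzyl-3-[(2S,3R)-3-hydroxy-2-methyl-7-(trimethylsilyl)hept-6-ynoyl]oxazolidin-2-one, via boron enolate 4 (not isolated)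
Conditions: n-Bu2BOTf, i-Pr2NEt, CH2Cl2, 0 °C; then 2, −78 to 0 °C; then pH 7 buffer, MeOH, H2O2, 0 °C
Reagents that add atoms: none
Why: Evans syn aldol: the (Z)-boron enolate 4 reacts through a chair Zimmerman–Traxler transition state on the face away from the benzyl group, which sets C4 (S) and C3 (R) in one step.

Step 3
Reactants: 5 (S)-4-benzyl-3-[(2S,3R)-3-hydroxy-2-methyl-7-(trimethylsilyl)hept-6-ynoyl]oxazolidin-2-one
Product: 6 (2S,3R)-3-hydroxy-N-methoxy-N,2-dimethyl-7-(trimethylsilyl)hept-6-ynamide
Conditions: MeNH(OMe)·HCl, AlMe3, CH2Cl2, −20 to 0 °C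
Reagents that add atoms: N,O-dimethylhydroxylamine hydrochloride, CNOC.Cl
Why: Weinreb amide formation by aluminium-amide transamination; the free β-hydroxyl binds aluminium and directs attack to the exocyclic carbonyl, so the auxiliary leaves without epimerisation at C4.

Step 4
Reactants: 6 (2S,3R)-3-hydroxy-N-methoxy-N,2-dimethyl-7-(trimethylsilyl)hept-6-ynamide
Product: 7 (2S,3R)-3-[(tert-butyldimethylsilyl)oxy]-N-methoxy-N,2-dimethyl-7-(trimethylsilyl)hept-6-ynamide
Conditions: TBSOTf, 2,6-lutidine, CH2Cl2, −78 to 0 °C
Reagents that add atoms: tert-butyldimethylsilyl triflate, CC(C)(C)[Si](C)(C)OS(=O)(=O)C(F)(F)F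
Why: Silylation of the secondary alcohol with a silyl triflate and a hindered base; the ether blocks retro-aldol cleavage and is stable to every step up to step 15.

Step 5
Reactants: 7 (2S,3R)-3-[(tert-butyldimethylsilyl)oxy]-N-methoxy-N,2-dimethyl-7-(trimethylsilyl)hept-6-ynamide; 8 2-(2-bromoethyl)-2-methyl-1,3-dioxolane
Product: 10 (4S,5R)-5-[(tert-butyldimethylsilyl)oxy]-4-methyl-1-(2-methyl-1,3-dioxolan-2-yl)-9-(trimethylsilyl)non-8-yn-3-one, via Grignard reagent 9 (not isolated)
Conditions: 8, Mg, THF, 25 °C or below; then 7, THF, 0 °C; aq. NH4Cl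
Reagents that add atoms: none
Why: Grignard acylation of a Weinreb amide: the chelated tetrahedral intermediate prevents over-addition, and the silicon cap on the alkyne means no acetylide can form and compete.

Step 6
Reactants: 10 (4S,5R)-5-[(tert-butyldimethylsilyl)oxy]-4-methyl-1-(2-methyl-1,3-dioxolan-2-yl)-9-(trimethylsilyl)non-8-yn-3-one
Product: 11 tert-butyldimethyl{[(2S,3R)-2-(5-methylfuran-2-yl)-7-(trimethylsilyl)hept-6-yn-3-yl]oxy}silane
Conditions: p-TsOH·H2O (10 mol%), toluene, 60 °C
Reagents that add atoms: none
Why: Paal–Knorr furan synthesis on the masked 1,4-diketone: acid opens the dioxolane, the ketone oxygen closes on the oxocarbenium ion and loss of the diol aromatises; catalytic acid and moderate temperature limit enolisation toward C4.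

Step 7
Reactants: 11 tert-butyldimethyl{[(2S,3R)-2-(5-methylfuran-2-yl)-7-(trimethylsilyl)hept-6-yn-3-yl]oxy}silane
Product: 12 tert-butyldimethyl{[(2S,3R)-2-(5-methylfuran-2-yl)hept-6-yn-3-yl]oxy}silane
Conditions: K2CO3 (cat.), MeOH, rt
Reagents that add atoms: none
Why: Methanolysis of the alkynyl–silicon bond; the secondary silyl ether is inert to methanolic carbonate.

Step 8
Reactants: 12 tert-butyldimethyl{[(2S,3R)-2-(5-methylfuran-2-yl)hept-6-yn-3-yl]oxy}silane
Product: 14 methyl (6R,7S)-6-[(tert-butyldimethylsilyl)oxy]-7-(5-methylfuran-2-yl)oct-2-ynoate, via lithium acetylide 13 (not isolated)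
Conditions: n-BuLi, THF, −78 °C; then ClCO2Me, −78 to 0 °C
Reagents that add atoms: methyl chloroformate, COC(=O)Cl
Why: The terminal alkyne is the only acidic C–H; C-acylation of acetylide 13 with the chloroformate gives the ynoate.

Step 9
Reactants: 14 methyl (6R,7S)-6-[(tert-butyldimethylsilyl)oxy]-7-(5-methylfuran-2-yl)oct-2-ynoate
Product: 15 methyl (2Z,6R,7S)-6-[(tert-butyldimethylsilyl)oxy]-3-methyl-7-(5-methylfuran-2-yl)oct-2-enoate
Conditions: Me2CuLi (from MeLi and CuI), THF, −78 °C; MeOH then aq. NH4Cl at −78 °C
Reagents that add atoms: lithium dimethylcuprate, [Li+].C[Cu-]C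
Why: Stereospecific syn carbocupration of an ynoate: methyl and copper add to the same side, and protonation at −78 °C, before the vinylcopper can equilibrate, gives the (Z)-enoate with the ester cis to the chain.

Step 10
Reactants: 15 methyl (2Z,6R,7S)-6-[(tert-butyldimethylsilyl)oxy]-3-methyl-7-(5-methylfuran-2-yl)oct-2-enoate
Product: 16 methyl (3R,4S,5S,8S,9R,10S)-3-[(tert-butyldimethylsilyl)oxy]-5,8-epoxy-4,8,10-trimethyloctal-6-ene-9-carboxylate (ester and C1 syn to the oxygen bridge, C10 methyl anti)
Conditions: MeAlCl2 (1.1 equiv), CH2Cl2, −78 °C; Et3N then aq. NaHCO3 at −78 °C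
Reagents that add atoms: none
Why: Proposed new method: MeAlCl2 binds the ester carbonyl and lowers the LUMO of the (Z)-enoate so that the 2,5-dialkylfuran adds in a concerted, asynchronous [4+2], the C5–C10 bond (furan α-carbon to enoate β-carbon) running ahead of C8–C9; the closest known reaction type is the MeAlCl2-promoted intramolecular Diels–Alder reaction of furans with a four-atom tether to an enone, not yet extended to a β,β-disubstituted enoate that creates a quaternary carbon. Ring A closes through the tether C1–C4 as a six-membered chair in the exo mode, syn to the oxygen bridge, because an endo tether of this length would have to span the bicycle in a strained trans fashion; ring B is the new cyclohexene itself, closed as the boat of the 7-oxanorbornene. C5 and C8 are fixed together by suprafacial addition to one furan face, and C9 and C10 follow from the (Z)-geometry, which puts the ester on the side of the tether (exo) and the C10 methyl endo. The furan face is chosen by the aldol centres: only one exo chair holds both the C3 silyloxy and the C4 methyl group equatorial, and the other would force the C4 methyl into a 1,3-diaxial clash with the C10 methyl. The step needs exo selectivity, facial selectivity and a favourable equilibrium; the first two come from the tether length and from C3/C4, the third from the 2,5-dialkyl furan, the branched tether, the low temperature and a cold quench that removes the Lewis acid before cycloreversion can begin.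

Step 11
Reactants: 16 methyl (3R,4S,5S,8S,9R,10S)-3-[(tert-butyldimethylsilyl)oxy]-5,8-epoxy-4,8,10-trimethyloctal-6-ene-9-carboxylate
Product: 17 methyl (3R,4S,5S,8S,9R,10S)-3-[(tert-butyldimethylsilyl)oxy]-5,8-epoxy-4,8,10-trimethyldecalin-9-carboxylate
Conditions: H2 (1 atm), Pd/C, EtOAc, 0 °C, on crude 16
Reagents that add atoms: none
Why: Catalytic hydrogenation of the strained disubstituted C6–C7 alkene closes the retro-Diels–Alder pathway; the minor facial diastereomer of step 10 is removed here by chromatography, because C3 and C4 are erased later and it would otherwise end as the enantiomer.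

Step 12
Reactants: 17 methyl (3R,4S,5S,8S,9R,10S)-3-[(tert-butyldimethylsilyl)oxy]-5,8-epoxy-4,8,10-trimethyldecalin-9-carboxylate
Product: 18 [(3R,4S,5S,8S,9S,10S)-3-[(tert-butyldimethylsilyl)oxy]-5,8-epoxy-4,8,10-trimethyldecalin-9-yl]methanol
Conditions: LiAlH4, THF, 0 °C to rt
Reagents that add atoms: none
Why: Hydride reduction of the hindered ester to the primary alcohol; the reagent is not basic enough to cause β-elimination of the C8–O bond.

Step 13
Reactants: 18 [(3R,4S,5S,8S,9S,10S)-3-[(tert-butyldimethylsilyl)oxy]-5,8-epoxy-4,8,10-trimethyldecalin-9-yl]methanol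
Product: 19 (3R,4S,5S,8S,9R,10S)-3-[(tert-butyldimethylsilyl)oxy]-5,8-epoxy-4,8,10-trimethyldecalin-9-carbaldehyde
Conditions: Dess–Martin periodinane, pyridine, CH2Cl2, 0 °C
Reagents that add atoms: none
Why: Buffered Dess–Martin oxidation gives the aldehyde without base, so the C9 hydrogen (α to the carbonyl, β to the bridge oxygen) is not removed; 19 is used crude.

Step 14
Reactants: 19 (3R,4S,5S,8S,9R,10S)-3-[(tert-butyldimethylsilyl)oxy]-5,8-epoxy-4,8,10-trimethyldecalin-9-carbaldehyde
Product: 20 tert-butyl{[(3R,4S,5S,8S,9R,10S)-9-ethenyl-5,8-epoxy-4,8,10-trimethyldecalin-3-yl]oxy}dimethylsilane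
Conditions: Ph3PCH3Br, KN(SiMe3)2, THF, 0 °C; then 19, −78 to 0 °C
Reagents that add atoms: methyltriphenylphosphonium bromide, C[P+](c1ccccc1)(c1ccccc1)c1ccccc1.[Br-]
Why: Wittig methylenation with the salt-free ylide at low temperature; addition to the aldehyde is faster than deprotonation at the hindered C9, and once the carbonyl is gone the C8–O bond is no longer β to an acidifying group.

Step 15
Reactants: 20 tert-butyl{[(3R,4S,5S,8S,9R,10S)-9-ethenyl-5,8-epoxy-4,8,10-trimethyldecalin-3-yl]oxy}dimethylsilane
Product: 21 (3R,4S,5S,8S,9R,10S)-9-ethenyl-5,8-epoxy-4,8,10-trimethyldecalin-3-ol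
Conditions: TBAF, THF, rt
Reagents that add atoms: none
Why: Fluoride cleavage of the secondary silyl ether; the oxygen bridge and the vinyl group are inert.

Step 16
Reactants: 21 (3R,4S,5S,8S,9R,10S)-9-ethenyl-5,8-epoxy-4,8,10-trimethyldecalin-3-ol
Product: 22 (4R,5S,8S,9R,10S)-9-ethenyl-5,8-epoxy-4,8,10-trimethyldecalin-3-one
Conditions: Dess–Martin periodinane, pyridine, CH2Cl2, 0 °C
Reagents that add atoms: none
Why: Dess–Martin oxidation of the secondary alcohol gives the C3 ketone, in which the C5–O bond is now β to the carbonyl.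

Step 17
Reactants: 22 (4R,5S,8S,9R,10S)-9-ethenyl-5,8-epoxy-4,8,10-trimethyldecalin-3-one
Product: 23 (8S,9R,10S)-9-ethenyl-8-hydroxy-4,8,10-trimethyloctal-4-en-3-one
Conditions: DBU, CH2Cl2, rt
Reagents that add atoms: none
Why: E1cB β-elimination: the C3/C4 enolate expels the C5 oxygen, whose bond is axial to ring A and aligned with the enolate π system, and the strain of the bicycle is released. Only C5–O can leave, so the C8–O bond and its configuration are kept while C4 is erased.

Step 18
Reactants: 23 (8S,9R,10S)-9-ethenyl-8-hydroxy-4,8,10-trimethyloctal-4-en-3-one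
Product: 25 (4S,5S,8S,9R,10R)-9-ethenyl-8-hydroxy-4-(hydroxymethyl)-4,8,10-trimethyldecalin-3-one, via lithium enolate 24 (not isolated)
Conditions: Li, NH3(l), THF, −78 °C; isoprene; NH3 removed; then CH2O (gas), THF, −78 °C; aq. NH4Cl
Reagents that add atoms: formaldehyde, C=O
Why: Dissolving-metal reduction of the enone with regiospecific enolate trapping (reductive alkylation): the tertiary 8-OH supplies the one proton that adds to C5 axially, anti to the C10 methyl (trans fusion). Formaldehyde then attacks enolate 24 at C4 from the equatorial face, away from the axial C10 methyl, which leaves the C4 methyl axial; the isolated vinyl group is not reduced.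

Step 19
Reactants: 25 (4S,5S,8S,9R,10R)-9-ethenyl-8-hydroxy-4-(hydroxymethyl)-4,8,10-trimethyldecalin-3-one
Product: 26 (3R,4S,5S,8S,9R,10R)-9-ethenyl-4-(hydroxymethyl)-4,8,10-trimethyldecalin-3,8-diol
Conditions: NaBH4, MeOH, 0 °C
Reagents that add atoms: none
Why: Axial hydride delivery to the 3-ketone, as in 4,4-disubstituted 3-oxo terpenoids, gives the equatorial 3-alcohol.

Step 20
Reactants: 26 (3R,4S,5S,8S,9R,10R)-9-ethenyl-4-(hydroxymethyl)-4,8,10-trimethyldecalin-3,8-diol
Product: 27 (3R,4S,5S,8S,9R,10R)-4-{[(tert-butyldimethylsilyl)oxy]methyl}-9-ethenyl-4,8,10-trimethyldecalin-3,8-diol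
Conditions: TBSCl, imidazole, CH2Cl2, 0 °C
Reagents that add atoms: tert-butyldimethylsilyl chloride, CC(C)(C)[Si](C)(C)Cl
Why: The primary hydroxyl is silylated much faster than the secondary one next to the quaternary C4 or the tertiary one; this keeps the primary oxygen out of the later acetylation.

Step 21
Reactants: 27 (3R,4S,5S,8S,9R,10R)-4-{[(tert-butyldimethylsilyl)oxy]methyl}-9-ethenyl-4,8,10-trimethyldecalin-3,8-diol; 28 chloroprene (2-chlorobuta-1,3-diene)
Product: 30 (3R,4S,5S,8S,9R,10R)-4-{[(tert-butyldimethylsilyl)oxy]methyl}-4,8,10-trimethyl-9-(3-methylidenepent-4-en-1-yl)decalin-3,8-diol, via alkylborane 29 (not isolated)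
Conditions: 9-BBN (excess), THF, 0 to 40 °C; then 28, Pd(OAc)2, SPhos, aq. K3PO4, THF, 45 °C
Reagents that add atoms: none
Why: Anti-Markovnikov hydroboration of the only alkene gives the primary alkylborane 29, and B-alkyl Suzuki–Miyaura coupling with the alkenyl chloride under an electron-rich phosphine forms C12–C13. The excess 9-BBN covers the two free hydroxyls, which the aqueous base releases again.

Step 22
Reactants: 30 (3R,4S,5S,8S,9R,10R)-4-{[(tert-butyldimethylsilyl)oxy]methyl}-4,8,10-trimethyl-9-(3-methylidenepent-4-en-1-yl)decalin-3,8-diol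
Product: 31 (3R,4S,5S,8S,9R,10R)-4-{[(tert-butyldimethylsilyl)oxy]methyl}-8-hydroxy-4,8,10-trimethyl-9-(3-methylidenepent-4-en-1-yl)decalin-3-yl acetate
Conditions: Ac2O, pyridine, DMAP (cat.), CH2Cl2, 0 °C to rt
Reagents that add atoms: acetic anhydride, CC(=O)OC(C)=O
Why: Acetylation of the equatorial secondary alcohol; the tertiary 8-OH does not react under these conditions and the primary oxygen is silylated.

Step 23
Reactants: 31 (3R,4S,5S,8S,9R,10R)-4-{[(tert-butyldimethylsilyl)oxy]methyl}-8-hydroxy-4,8,10-trimethyl-9-(3-methylidenepent-4-en-1-yl)decalin-3-yl acetate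
Product: 32 (3R,4S,5S,8S,9R,10R)-8-hydroxy-4-(hydroxymethyl)-4,8,10-trimethyl-9-(3-methylidenepent-4-en-1-yl)decalin-3-yl acetate (CNP0313672.1)
Conditions: HF·pyridine, pyridine, THF, 0 °C
Reagents that add atoms: none
Why: Buffered HF·pyridine removes the primary silyl ether under weakly acidic conditions, which avoid base-induced migration of the acetate to the freed primary hydroxyl and spare the diene and the tertiary alcohol.

## Compound list

1 | 5-(trimethylsilyl)pent-4-yn-1-ol | C[Si](C)(C)C#CCCCO | starting material
2 | 5-(trimethylsilyl)pent-4-ynal | C[Si](C)(C)C#CCCC=O | intermediate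
3 | (S)-4-benzyl-3-propionyloxazolidin-2-one | CCC(=O)N1[C@@H](Cc2ccccc2)COC1=O | starting material
4 | (Z)-dibutylboron enolate of 3 | C/C=C(/N1[C@@H](Cc2ccccc2)COC1=O)OB(CCCC)CCCC | intermediate
5 | (S)-4-benzyl-3-[(2S,3R)-3-hydroxy-2-methyl-7-(trimethylsilyl)hept-6-ynoyl]oxazolidin-2-one | C[Si](C)(C)C#CCC[C@@H](O)[C@H](C)C(=O)N1[C@@H](Cc2ccccc2)COC1=O | intermediate
6 | (2S,3R)-3-hydroxy-N-methoxy-N,2-dimethyl-7-(trimethylsilyl)hept-6-ynamide | C[Si](C)(C)C#CCC[C@@H](O)[C@H](C)C(=O)N(C)OC | intermediate
7 | (2S,3R)-3-[(tert-butyldimethylsilyl)oxy]-N-methoxy-N,2-dimethyl-7-(trimethylsilyl)hept-6-ynamide | C[Si](C)(C)C#CCC[C@@H](O[Si](C)(C)C(C)(C)C)[C@H](C)C(=O)N(C)OC | intermediate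
8 | 2-(2-bromoethyl)-2-methyl-1,3-dioxolane | CC1(CCBr)OCCO1 | starting material
9 | [2-(2-methyl-1,3-dioxolan-2-yl)ethyl]magnesium bromide | CC1(CC[Mg]Br)OCCO1 | intermediate
10 | (4S,5R)-5-[(tert-butyldimethylsilyl)oxy]-4-methyl-1-(2-methyl-1,3-dioxolan-2-yl)-9-(trimethylsilyl)non-8-yn-3-one | C[Si](C)(C)C#CCC[C@@H](O[Si](C)(C)C(C)(C)C)[C@H](C)C(=O)CCC1(C)OCCO1 | intermediate
11 | tert-butyldimethyl{[(2S,3R)-2-(5-methylfuran-2-yl)-7-(trimethylsilyl)hept-6-yn-3-yl]oxy}silane | C[Si](C)(C)C#CCC[C@@H](O[Si](C)(C)C(C)(C)C)[C@H](C)c1ccc(C)o1 | intermediate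
12 | tert-butyldimethyl{[(2S,3R)-2-(5-methylfuran-2-yl)hept-6-yn-3-yl]oxy}silane | C#CCC[C@@H](O[Si](C)(C)C(C)(C)C)[C@H](C)c1ccc(C)o1 | intermediate
13 | lithium acetylide of 12 | [Li]C#CCC[C@@H](O[Si](C)(C)C(C)(C)C)[C@H](C)c1ccc(C)o1 | intermediate
14 | methyl (6R,7S)-6-[(tert-butyldimethylsilyl)oxy]-7-(5-methylfuran-2-yl)oct-2-ynoate | COC(=O)C#CCC[C@@H](O[Si](C)(C)C(C)(C)C)[C@H](C)c1ccc(C)o1 | intermediate
15 | methyl (2Z,6R,7S)-6-[(tert-butyldimethylsilyl)oxy]-3-methyl-7-(5-methylfuran-2-yl)oct-2-enoate | COC(=O)/C=C(C)\CC[C@@H](O[Si](C)(C)C(C)(C)C)[C@H](C)c1ccc(C)o1 | intermediate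
16 | methyl (3R,4S,5S,8S,9R,10S)-3-[(tert-butyldimethylsilyl)oxy]-5,8-epoxy-4,8,10-trimethyloctal-6-ene-9-carboxylate | COC(=O)[C@@H]1[C@]2(C)CC[C@@H](O[Si](C)(C)C(C)(C)C)[C@H](C)[C@]23O[C@@]1(C)C=C3 | intermediate
17 | methyl (3R,4S,5S,8S,9R,10S)-3-[(tert-butyldimethylsilyl)oxy]-5,8-epoxy-4,8,10-trimethyldecalin-9-carboxylate | COC(=O)[C@@H]1[C@]2(C)CC[C@@H](O[Si](C)(C)C(C)(C)C)[C@H](C)[C@]23O[C@@]1(C)CC3 | intermediate
18 | [(3R,4S,5S,8S,9S,10S)-3-[(tert-butyldimethylsilyl)oxy]-5,8-epoxy-4,8,10-trimethyldecalin-9-yl]methanol | OC[C@@H]1[C@]2(C)CC[C@@H](O[Si](C)(C)C(C)(C)C)[C@H](C)[C@]23O[C@@]1(C)CC3 | intermediate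
19 | (3R,4S,5S,8S,9R,10S)-3-[(tert-butyldimethylsilyl)oxy]-5,8-epoxy-4,8,10-trimethyldecalin-9-carbaldehyde | O=C[C@@H]1[C@]2(C)CC[C@@H](O[Si](C)(C)C(C)(C)C)[C@H](C)[C@]23O[C@@]1(C)CC3 | intermediate
20 | tert-butyl{[(3R,4S,5S,8S,9R,10S)-9-ethenyl-5,8-epoxy-4,8,10-trimethyldecalin-3-yl]oxy}dimethylsilane | C=C[C@@H]1[C@]2(C)CC[C@@H](O[Si](C)(C)C(C)(C)C)[C@H](C)[C@]23O[C@@]1(C)CC3 | intermediate
21 | (3R,4S,5S,8S,9R,10S)-9-ethenyl-5,8-epoxy-4,8,10-trimethyldecalin-3-ol | C=C[C@@H]1[C@]2(C)CC[C@@H](O)[C@H](C)[C@]23O[C@@]1(C)CC3 | intermediate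
22 | (4R,5S,8S,9R,10S)-9-ethenyl-5,8-epoxy-4,8,10-trimethyldecalin-3-one | C=C[C@@H]1[C@]2(C)CCC(=O)[C@H](C)[C@]23O[C@@]1(C)CC3 | intermediate
23 | (8S,9R,10S)-9-ethenyl-8-hydroxy-4,8,10-trimethyloctal-4-en-3-one | C=C[C@@H]1[C@]2(C)CCC(=O)C(C)=C2CC[C@]1(C)O | intermediate
24 | dilithium 3-enolate 8-alkoxide of (5S,8S,9R,10R)-9-ethenyl-8-hydroxy-4,8,10-trimethyldecalin-3-one | C=C[C@@H]1[C@]2(C)CCC(O[Li])=C(C)[C@H]2CC[C@]1(C)O[Li] | intermediate
25 | (4S,5S,8S,9R,10R)-9-ethenyl-8-hydroxy-4-(hydroxymethyl)-4,8,10-trimethyldecalin-3-one | C=C[C@@H]1[C@]2(C)CCC(=O)[C@](C)(CO)[C@H]2CC[C@]1(C)O | intermediate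
26 | (3R,4S,5S,8S,9R,10R)-9-ethenyl-4-(hydroxymethyl)-4,8,10-trimethyldecalin-3,8-diol | C=C[C@@H]1[C@]2(C)CC[C@@H](O)[C@](C)(CO)[C@H]2CC[C@]1(C)O | intermediate
27 | (3R,4S,5S,8S,9R,10R)-4-{[(tert-butyldimethylsilyl)oxy]methyl}-9-ethenyl-4,8,10-trimethyldecalin-3,8-diol | C=C[C@@H]1[C@]2(C)CC[C@@H](O)[C@](C)(CO[Si](C)(C)C(C)(C)C)[C@H]2CC[C@]1(C)O | intermediate
28 | chloroprene (2-chlorobuta-1,3-diene) | C=CC(Cl)=C | starting material
29 | B-alkyl-9-borabicyclo[3.3.1]nonane from 27 (boron on C12) | B1(CC[C@@H]2[C@]3(C)CC[C@@H](O)[C@](C)(CO[Si](C)(C)C(C)(C)C)[C@H]3CC[C@]2(C)O)C2CCCC1CCC2 | intermediate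
30 | (3R,4S,5S,8S,9R,10R)-4-{[(tert-butyldimethylsilyl)oxy]methyl}-4,8,10-trimethyl-9-(3-methylidenepent-4-en-1-yl)decalin-3,8-diol | C=CC(=C)CC[C@@H]1[C@]2(C)CC[C@@H](O)[C@](C)(CO[Si](C)(C)C(C)(C)C)[C@H]2CC[C@]1(C)O | intermediate
31 | (3R,4S,5S,8S,9R,10R)-4-{[(tert-butyldimethylsilyl)oxy]methyl}-8-hydroxy-4,8,10-trimethyl-9-(3-methylidenepent-4-en-1-yl)decalin-3-yl acetate | C=CC(=C)CC[C@@H]1[C@]2(C)CC[C@@H](OC(C)=O)[C@](C)(CO[Si](C)(C)C(C)(C)C)[C@H]2CC[C@]1(C)O | intermediate
32 | (3R,4S,5S,8S,9R,10R)-8-hydroxy-4-(hydroxymethyl)-4,8,10-trimethyl-9-(3-methylidenepent-4-en-1-yl)decalin-3-yl acetate | C=CC(=C)CC[C@@H]1[C@]2(C)CC[C@@H](OC(C)=O)[C@](C)(CO)[C@H]2CC[C@]1(C)O | target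

## Step count and least certain steps

Total: 23 steps. Longest linear sequence: 23 steps, from 1 to 32; compounds 3, 8 and 28 enter along the way.

**Step 10 (key step, carries the label "Proposed new method:").** The cycloaddition may not start, because a β,β-disubstituted ester is a weak dienophile even when complexed. The adduct may revert on warming, because the equilibrium with an aromatic diene can be unfavourable. The Lewis acid may instead cause electrophilic attack on the furan or its polymerisation. Facial selectivity may be incomplete, which would erode the enantiomeric purity once C3 and C4 are erased.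

Fallback, known chemistry only, from 15 back to 23: the furan is used as the masked 1,4-diketone it was made from and the two bonds are formed reductively.
- mCPBA (CH2Cl2, 0 °C) opens the furan of 15 to the cis-enedione F1, and Zn/AcOH reduces its C6–C7 double bond to the saturated 1,4-diketone F2.
- SmI2 (THF, t-BuOH, −78 °C) generates the C5 ketyl, which adds 6-exo to C10 of the enoate. The samarium enolate so formed closes ring B by aldol addition to the C8 ketone and gives the 5,8-dihydroxy ester F3. The three oxygens are held on one face by trivalent samarium and the C10 methyl is axial.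
- The two tertiary hydroxyls are capped (TMSOTf, 2,6-lutidine) to the bis(trimethylsilyl) ether F4, and the operations of steps 12–17 are repeated. LiAlH4 gives the primary alcohol F5, Dess–Martin oxidation the aldehyde F6, and Wittig methylenation the vinyl compound F7. TBAF removes all three silyl groups to give the triol F8, Dess–Martin oxidation of its only secondary alcohol gives the β-hydroxy ketone F9, and dehydration with DBU returns to the route at 23.
- In this detour C9 rests on chelation and not on alkene geometry, which is why it is the fallback and not the plan.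

**Step 18.** The enolate may exchange protons or equilibrate before the C–C bond forms. Gaseous formaldehyde may polymerise and give low conversion. The new hydroxymethyl group may be lost by retro-aldol cleavage during work-up. C5 may be protonated from the wrong face because of the axial C9 substituent. Fallback from 23 back to 25: the reduction is run as before, but enolate 24 is quenched with TMSCl/Et3N and isolated as the bis(trimethylsilyl) compound (C3 silyl enol ether, 8-silyl ether) F10. A Mukaiyama hydroxymethylation with aqueous formaldehyde and Yb(OTf)3 in THF then forms the C4–CH2OH bond under neutral conditions and releases the 8-hydroxyl, giving 25.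

**Step 21.** Oxidative addition to the alkenyl chloride may be slow. Chloroprene and the product diene may oligomerise under palladium. The alkylborane may be lost by protodeboronation. Fallback from 27 (through 29) back to 30: the diene is not coupled intact but finished by olefination. Alkylborane 29 is coupled with 2-bromoprop-2-en-1-ol (PdCl2(dppf), AsPh3, Cs2CO3, DMF/THF/H2O, rt) to the 2-substituted allylic alcohol F11. MnO2 oxidises only this allylic alcohol to the enal F12, and Wittig methylenation (Ph3P=CH2, THF, −78 to 0 °C) gives 30.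

**Step 14.** The ylide may deprotonate C9 and not add to the hindered aldehyde. This would lead to β-elimination of the C8–O bond (bridge opening on the wrong side) or to epimerisation at C9. Fallback from 19 back to 20: a Peterson olefination separates addition from elimination. The non-basic reagent from Me3SiCH2MgCl and CeCl3 (THF, −78 °C) adds to 19 to give the β-hydroxysilane F13, which no longer has a carbonyl, and KH (THF, 0 °C to rt) then eliminates it to 20.

## Further compounds

F1 | step 10 | methyl (2Z,6R,7S,9Z)-6-[(tert-butyldimethylsilyl)oxy]-3,7-dimethyl-8,11-dioxododeca-2,9-dienoate | COC(=O)/C=C(C)\CC[C@@H](O[Si](C)(C)C(C)(C)C)[C@H](C)C(=O)/C=C\C(C)=O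
F2 | step 10 | methyl (2Z,6R,7S)-6-[(tert-butyldimethylsilyl)oxy]-3,7-dimethyl-8,11-dioxododec-2-enoate | COC(=O)/C=C(C)\CC[C@@H](O[Si](C)(C)C(C)(C)C)[C@H](C)C(=O)CCC(C)=O
F3 | step 10 | methyl 3-[(tert-butyldimethylsilyl)oxy]-5,8-dihydroxy-4,8,10-trimethyldecalin-9-carboxylate (5-OH, 8-OH and ester on one face, C10 methyl opposite) | COC(=O)[C@@H]1[C@]2(C)CC[C@@H](O[Si](C)(C)C(C)(C)C)[C@H](C)[C@@]2(O)CC[C@]1(C)O
F4 | step 10 | 5,8-bis(trimethylsilyl) ether of F3 | COC(=O)[C@@H]1[C@]2(C)CC[C@@H](O[Si](C)(C)C(C)(C)C)[C@H](C)[C@@]2(O[Si](C)(C)C)CC[C@]1(C)O[Si](C)(C)C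
F5 | step 10 | [3-[(tert-butyldimethylsilyl)oxy]-4,8,10-trimethyl-5,8-bis(trimethylsilyloxy)decalin-9-yl]methanol | OC[C@@H]1[C@]2(C)CC[C@@H](O[Si](C)(C)C(C)(C)C)[C@H](C)[C@@]2(O[Si](C)(C)C)CC[C@]1(C)O[Si](C)(C)C
F6 | step 10 | 3-[(tert-butyldimethylsilyl)oxy]-4,8,10-trimethyl-5,8-bis(trimethylsilyloxy)decalin-9-carbaldehyde | O=C[C@@H]1[C@]2(C)CC[C@@H](O[Si](C)(C)C(C)(C)C)[C@H](C)[C@@]2(O[Si](C)(C)C)CC[C@]1(C)O[Si](C)(C)C
F7 | step 10 | 3-[(tert-butyldimethylsilyl)oxy]-9-ethenyl-4,8,10-trimethyl-5,8-bis(trimethylsilyloxy)decalin | C=C[C@@H]1[C@]2(C)CC[C@@H](O[Si](C)(C)C(C)(C)C)[C@H](C)[C@@]2(O[Si](C)(C)C)CC[C@]1(C)O[Si](C)(C)C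
F8 | step 10 | 9-ethenyl-4,8,10-trimethyldecalin-3,5,8-triol | C=C[C@@H]1[C@]2(C)CC[C@@H](O)[C@H](C)[C@@]2(O)CC[C@]1(C)O
F9 | step 10 | 9-ethenyl-5,8-dihydroxy-4,8,10-trimethyldecalin-3-one | C=C[C@@H]1[C@]2(C)CCC(=O)[C@H](C)[C@@]2(O)CC[C@]1(C)O
F10 | step 18 | (5S,8S,9R,10R)-9-ethenyl-4,8,10-trimethyl-3,8-bis(trimethylsilyloxy)octal-3-ene | C=C[C@@H]1[C@]2(C)CCC(O[Si](C)(C)C)=C(C)[C@H]2CC[C@]1(C)O[Si](C)(C)C
F11 | step 21 | (3R,4S,5S,8S,9R,10R)-4-{[(tert-butyldimethylsilyl)oxy]methyl}-9-[3-(hydroxymethyl)but-3-en-1-yl]-4,8,10-trimethyldecalin-3,8-diol | C=C(CO)CC[C@@H]1[C@]2(C)CC[C@@H](O)[C@](C)(CO[Si](C)(C)C(C)(C)C)[C@H]2CC[C@]1(C)O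
F12 | step 21 | 2-methylidene-4-[(3R,4S,5S,8S,9R,10R)-4-{[(tert-butyldimethylsilyl)oxy]methyl}-3,8-dihydroxy-4,8,10-trimethyldecalin-9-yl]butanal | C=C(C=O)CC[C@@H]1[C@]2(C)CC[C@@H](O)[C@](C)(CO[Si](C)(C)C(C)(C)C)[C@H]2CC[C@]1(C)O
F13 | step 14 | 1-[(3R,4S,5S,8S,9S,10S)-3-[(tert-butyldimethylsilyl)oxy]-5,8-epoxy-4,8,10-trimethyldecalin-9-yl]-2-(trimethylsilyl)ethanol (both epimers at the carbinol carbon) | C[Si](C)(C)CC(O)[C@@H]1[C@]2(C)CC[C@@H](O[Si](C)(C)C(C)(C)C)[C@H](C)[C@]23O[C@@]1(C)CC3
A1 | alternative 1 | 8-hydroxy-4,8,10-trimethyloctal-4-ene-3,9-dione | O=C1[C@]2(C)CCC(=O)C(C)=C2CC[C@]1(C)O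
A2 | alternative 2 | cis-fused methylenecyclobutane photoadduct of the acetonide-protected 8-methyl-8-en-7-one | C=C1C[C@@H]2[C@]3(C)CC[C@H]4OC(C)(C)OC[C@]4(C)[C@H]3CC(=O)[C@]12C
A3 | alternative 2 | allene (propadiene) | C=C=C
A4 | alternative 3 | trans-decalin 9-ketone with C3–C4 tert-butyldimethylsilyl enol ether and 8-methoxymethyl ether | O=C1[C@]2(C)CCC(O[Si](C)(C)C(C)(C)C)=C(C)[C@H]2CC[C@]1(C)OCOC
A5 | alternative 3 | (S)-linalool | C=C[C@@](C)(O)CCC=C(C)C
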